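The percentage point of the substrate pair charged is the unit here, and the coupling partner, taken as the limiting reagent at one per substrate, allows a loss of 30.0%.

| setting | eta | alpha | ochre | blue |
|---|---|---|---|---|
| left-handed substrate | 15 mM | 15 mM | 15 mM | 15 mM |
| right-handed substrate | 15 mM | 15 mM | 15 mM | 15 mM |
| coupling partner | 9 mM | 9 mM | 9.00 mM | 9.00 mM |
| catalyst | 0.17 mM | 0.60 mM | 0.30 mM | 1.0 mM |
| remark | run made earlier | run made earlier |  |  |
| time |  |  | 5.0 h | 5.0 h |

| run | time / h | right-handed substrate / % | left-handed substrate / % |
|---|---|---|---|
| eta | 0.833 | 49.2 | 46.7 |
| eta | 2.00 | 48.3 | 43.9 |
| eta | 2.50 | 46.7 | 44.2 |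
| eta | 4.00 | 44.9 | 42.7 |
| alpha | 0.417 | 50.0 | 41.9 |
| alpha | 1.33 | 46.8 | 39.6 |
| alpha | 2.50 | 43.0 | 37.0 |
| alpha | 4.00 | 39.2 | 36.1 |

(readings scatter by 0.5 percentage points)

- catalyst is single-handed; left-handed substrate and right-handed substrate are mirror images of each other, charged as a racemate, each of them at the stated concentration
- what was read earlier has a scatter of 0.5 percentage points, one standard deviation
- an excess is the difference of the two amounts in percent of their sum
- an excess is below zero if the other one leads

1. which one finishes higher in excess of right-handed substrate over left-handed substrate among what is left of the two ("neither" within 2 percentage points) (ochre / blue / neither)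
2. excess of right-handed substrate over left-handed substrate among what is left of the two at the end, ochre
3. excess of right-handed substrate over left-handed substrate among what is left of the two at the end, blue

Two times carry the reckoning. Taking the coupling to draw on the left-handed substrate, the right-handed substrate falls by crossing over (racemisation), so half the mean gap between the two, over that fall per hour, reads as 1.01 h in alpha, the gap-closing time. Eta, with less catalyst, reads 1.07 h. The gap then stands near the coupling rate times this time.

The other time is the partner's: its remainder in alpha's last two readings falls by a factor e in 2.36 h. Scaled inversely with c(catalyst), that gives 4.73 h in ochre and 1.42 h in blue. Replacing second-half coupling by its mean, this reckoning gives 3.65% for ochre and 2.43% for blue, so neither leads.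

The forecast differs: blue leads, with 1.5% for ochre and 8% for blue, whose burst is “followed by only about 17 points of later loss”.

The flasks give 3.21% for ochre and 2.55% for blue, so the outcome is neither.

    coupling partner + catalyst + left-handed substrate → catalyst + left-handed product (k = 2700 M⁻² min⁻¹)
    coupling partner + catalyst + right-handed substrate → catalyst + right-handed product (k = 68.0 M⁻² min⁻¹)
    left-handed substrate ⇌ right-handed substrate (k = 0.00740 min⁻¹)
    catalyst ⇌ dormant form (K = 2.20, k = 0.0670 min⁻¹)

In blue at 5.00 h, with 4.6% of the partner left, the coupling uses left-handed substrate at 0.048 of the forward interconversion rate. The gap-closing time as read from alpha's scattered readings, an estimate and not a constant of the flask, times each flask's mean second-half coupling, over the substrate left, gives 3.11% for ochre and 2.27% for blue.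

The runs are calculated with constants of no real substance, and the scatter is random.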